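Look at the slope.

| flask | X | E | remark | time |
|---|---|---|---|---|
| spring | 0.10 M | 0.050 mM | run made earlier |  |
| flask | 0.050 M | 0.0500 mM |  | 10 h |

spring run (percent of the X charged)

| time / min | X / % | D / % |
|---|---|---|
| 30.0 | 82.3 | 18.3 |
| 60.0 | 58.1 | 41.5 |
| 90.0 | 38.8 | 60.2 |
| 120 | 25.4 | 75.1 |

(scatter of a reading: 1 percentage point)

1. part of the X that has reacted at 10 h
2. pH of the solution at 10 h

- E is the free proton; pH is minus the decimal logarithm of its molar concentration
- what was read earlier has a scatter of 1 percentage point, one standard deviation
- a reading or a percentage of D counts all its forms, free or not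

At the bench you would plot ln X against time, lay one straight line through it and treat the gradient as a pseudo-first-order constant. So take s = 0.0131 min⁻¹, the mean slope, that is, the fall of ln X per minute between the first and last readings of the spring run.

Now find where the line stops working. Up to the first reading the slope is 0.00649 min⁻¹, in the last window it is 0.0141 min⁻¹, and their ratio of 2.17 says the run accelerates, so no line covers the start. From the first reading on, the last window over the second, 0.0116 min⁻¹, gives 1.22, so there the mean is a fair stand-in.

I assume that E grows as the root of D, a weak acid, so for this flask I scale s by 0.707 to 0.00924 min⁻¹. Over 10 h that leaves 0.392 % of X, so I commit to 99.6 % reacted. With the second window's 0.0116 min⁻¹ in place of s, 0.727 % of X is left, and with the slower 0.00649 min⁻¹ from the start of the run, 6.36 % is left, so my figure is an estimate with that spread. The time 10 h is 5.00 times the last reading's time, and I reckon no pH.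

The forecast, holding that “This suggests acid catalysis”, says 99.7 % and pH 3.57.

The flask gives 96.8 % and pH 4.17.

    X + E → J + E + D (k = 44.0 M⁻¹ min⁻¹)
    J ⇌ G + E, settled at all times (K = 2.50 × 10⁻⁶ M)
    X → J + D (k = 5.50 × 10⁻⁵ min⁻¹)
    J → Z (k = 0.0160 min⁻¹)
    L ⇌ D, rate k5*(cs5 - [D]) while solid is left; crystals form when [D] > cs5 (solubility = 32.0 mM, k = 0.210 min⁻¹)

So 3.2 % of X remains in the flask, a mean slope of 0.00574 min⁻¹ against the scaled 0.00924 min⁻¹. E stands at 134 % of its charge at 10.0 h, down from 214 % at 6.00 h in the neighbour flask, the same charge stopped at 6.0 h. For that neighbour flask the scaled s leaves 3.60 %, while it holds 7.8 % of X.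

The numbers in the tables stem from a simulated flask for substances that don't exist.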